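**Plan**

- Retrosynthesis: (a) remove the 5‑O‑methyl and benzyl ester groups; (b) open quinone ring A (C1, C2, C3, C4, C4a, C8a) at C1–C8a, C1–C2 and C3–C4, giving an aryl(methoxy)carbene complex of Cr(CO)5 (ring B plus C4), one CO ligand (C1) and a terminal 8‑ethynylchromone (C2, C3); (c) alkyne from an 8‑formylchromone; (d) pyranone ring from an o‑hydroxyacetophenone, ester from an aryl triflate, formyl group from symmetric 2,6‑dihydroxy‑4‑methylacetophenone.
- Forward: formylate the symmetric acetophenone, triflate the less hindered OH, carbonylate to the benzyl ester, close the pyranone ring with the remaining OH, homologate CHO to C≡CH. Make the carbene complex from 1‑bromo‑2‑methoxy‑4‑methylbenzene. Join the halves and build ring A in one benzannulation, oxidise to the quinone, deprotect.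
- Enabling feature: C1 of ring A is a carbonyl carbon bonded only to C2, C8a and O, ring A is para‑dioxygenated (C1, C4), and C8a is the single free ortho carbon of ring B next to C4a. C1 can therefore arrive as the central carbon of a dienylketene (O=C1=C2–C3=C4–C4a=C8a), whose 6π‑electrocyclisation makes the C1–C8a bond.
- Regiochemistry follows from the terminal alkyne (the chromonyl carbon bonds to C1) and from the methoxy group at C5, which blocks the second ortho position.
- Stereochemistry: the target has no stereocentre, so nothing is set.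

Key step: step 7

Remark: the SMILES assigns no configuration to the hindered aryl–quinone axis (quinone C2 to chromone C8), so this axis is left uncontrolled.

**Route**

Step 1
Reactants: 1 1-(2,6-dihydroxy-4-methylphenyl)ethan-1-one
Product: 2 3-acetyl-2,4-dihydroxy-6-methylbenzaldehyde
Conditions: Cl2CHOMe, TiCl4, CH2Cl2, 0 °C → rt; then 1 M HCl
Reagents that add atoms: dichloromethyl methyl ether, COC(Cl)Cl; water, O
Why: Rieche formylation should attack the only kind of free ring position (C3 and C5 are equivalent by symmetry, each ortho to one OH and para to the other), so one regioisomer is expected, and the new formyl group deactivates the ring against a second formylation.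

Step 2
Reactants: 2 3-acetyl-2,4-dihydroxy-6-methylbenzaldehyde
Product: 3 2-acetyl-4-formyl-3-hydroxy-5-methylphenyl trifluoromethanesulfonate
Conditions: PhNTf2 (1.05 equiv), Et3N, DMAP (cat.), CH2Cl2, 0 °C → rt
Reagents that add atoms: N-phenylbis(trifluoromethanesulfonimide), O=S(=O)(N(c1ccccc1)S(=O)(=O)C(F)(F)F)C(F)(F)F
Why: Regioselective phenol sulfonylation should occur at the 4‑OH, which has a free ortho C–H and is para to the formyl group, because the 2‑OH is flanked by formyl and acetyl groups and held in a salicylaldehyde‑type hydrogen bond.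

Step 3
Reactants: 3 2-acetyl-4-formyl-3-hydroxy-5-methylphenyl trifluoromethanesulfonate
Product: 4 benzyl 2-acetyl-4-formyl-3-hydroxy-5-methylbenzoate
Conditions: Pd(OAc)2 (5 mol %), dppp (6 mol %), CO (1 atm), BnOH, Et3N, DMF, 70 °C
Reagents that add atoms: carbon monoxide, [C-]#[O+]; benzyl alcohol, OCc1ccccc1
Why: Palladium‑catalysed alkoxycarbonylation of an electron‑poor aryl triflate (oxidative addition, CO insertion, alcoholysis of the acylpalladium) should tolerate the aldehyde, the ketone and the chelated phenol.

Step 4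
Reactants: 4 benzyl 2-acetyl-4-formyl-3-hydroxy-5-methylbenzoate
Product: 6 benzyl 8-formyl-7-methyl-4-oxo-4H-chromene-5-carboxylate, via enaminone 5 (not isolated)
Conditions: Me2NCH(OMe)2, toluene, 80 °C; then conc. HCl, CH2Cl2, rt
Reagents that add atoms: N,N-dimethylformamide dimethyl acetal, COC(OC)N(C)C
Why: In the enaminone chromone synthesis the acetyl methyl group condenses with the amide acetal and acid‑promoted conjugate addition of the only free phenol with loss of dimethylamine closes the pyranone ring, which places the formyl group at C8 and the ester at C5.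

Step 5
Reactants: 6 benzyl 8-formyl-7-methyl-4-oxo-4H-chromene-5-carboxylate
Product: 7 benzyl 8-ethynyl-7-methyl-4-oxo-4H-chromene-5-carboxylate
Conditions: MeC(O)C(N2)P(O)(OMe)2, NaOMe (1.3 equiv), THF, −78 °C → rt
Reagents that add atoms: dimethyl (1-diazo-2-oxopropyl)phosphonate (Ohira–Bestmann reagent), CC(=O)C(=[N+]=[N-])P(=O)(OC)OC
Why: In this Seyferth–Gilbert homologation the diazomethylphosphonate anion, released by methoxide at low temperature, adds to the aldehyde, and loss of dimethyl phosphate and N2 with a 1,2‑hydrogen shift gives the terminal alkyne, while stoichiometric base at −78 °C should spare the benzyl ester and the pyranone ring.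

Step 6
Reactants: 8 1-bromo-2-methoxy-4-methylbenzene
Product: 11 pentacarbonyl[methoxy(2-methoxy-4-methylphenyl)methylidene]chromium, via aryllithium 9 (not isolated), via lithium acylchromate 10 (not isolated)
Conditions: n-BuLi, Et2O, −78 → 0 °C; Cr(CO)6, 0 °C → rt; then Me3OBF4, CH2Cl2, 0 °C
Reagents that add atoms: hexacarbonylchromium Cr(CO)6, O=C=[Cr](=C=O)(=C=O)(=C=O)(=C=O)=C=O; trimethyloxonium tetrafluoroborate, C[O+](C)C.F[B-](F)(F)F
Why: Fischer carbene synthesis: bromine–lithium exchange, addition of the aryllithium to a CO ligand of Cr(CO)6 and O‑methylation of the acylchromate with Meerwein's salt.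

Step 7
Reactants: 11 pentacarbonyl[methoxy(2-methoxy-4-methylphenyl)methylidene]chromium; 7 benzyl 8-ethynyl-7-methyl-4-oxo-4H-chromene-5-carboxylate
Product: 14 benzyl 8-(5-methoxy-7-methyl-1,4-dioxo-1,4-dihydronaphthalen-2-yl)-7-methyl-4-oxo-4H-chromene-5-carboxylate, via dienylketene chromium complex 12 (not isolated), via naphthol chromium complex 13 (not isolated)
Conditions: THF, 55 °C, Ar; then (NH4)2Ce(NO3)6, MeCN/H2O, 0 °C
Reagents that add atoms: water, O
Why: Loss of one CO from 11 lets alkyne 7 coordinate and insert into the Cr=C bond with its bulky chromonyl‑bearing carbon next to a CO ligand, and CO insertion then gives the chromium‑bound dienylketene 12 (O=C1=C2–C3=C4–C4a=C8a). Ring A is closed by 6π‑electrocyclisation of this triene, in which the ketene carbon C1 bonds to C8a of the anisyl ring, and tautomerisation of the cyclohexadienone gives naphthol complex 13; this is the Dötz benzannulation, which is the closest known reaction type and applies directly. No stereocentre is formed. The regioselectivity needed is secured by the terminal alkyne, whose larger substituent ends up next to the CO‑derived carbon (chromone at C2, H at C3), and by the methoxy group at C5, which blocks the other ortho position so that closure can only occur at C8a. Six‑ring phenol formation should be favoured over indene, furan or cyclobutenone by‑products by the aryl(alkoxy)carbene, the ethereal solvent and the moderate temperature. (NH4)2Ce(NO3)6 then removes Cr(CO)3 and oxidises the 4‑methoxy‑1‑naphthol to the quinone, water supplying the C4 oxygen and methanol leaving.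

Step 8
Reactants: 14 benzyl 8-(5-methoxy-7-methyl-1,4-dioxo-1,4-dihydronaphthalen-2-yl)-7-methyl-4-oxo-4H-chromene-5-carboxylate
Product: 15 8-(5-hydroxy-7-methyl-1,4-dioxo-1,4-dihydronaphthalen-2-yl)-7-methyl-4-oxo-4H-chromene-5-carboxylic acid
Conditions: BCl3 (excess), CH2Cl2, −78 → 0 °C; then H2O
Reagents that add atoms: none
Why: Lewis‑acid dealkylation: BCl3 chelated between the C4 quinone carbonyl and the peri 5‑OMe lets chloride remove the methyl group, and the same reagent cleaves the benzyl ester at the benzylic C–O bond, while quinone and chromone rings should survive at low temperature.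

**Compound list**

1 | 1-(2,6-dihydroxy-4-methylphenyl)ethan-1-one | CC(=O)c1c(O)cc(C)cc1O | starting material
2 | 3-acetyl-2,4-dihydroxy-6-methylbenzaldehyde | CC(=O)c1c(O)cc(C)c(C=O)c1O | intermediate
3 | 2-acetyl-4-formyl-3-hydroxy-5-methylphenyl trifluoromethanesulfonate | CC(=O)c1c(OS(=O)(=O)C(F)(F)F)cc(C)c(C=O)c1O | intermediate
4 | benzyl 2-acetyl-4-formyl-3-hydroxy-5-methylbenzoate | CC(=O)c1c(C(=O)OCc2ccccc2)cc(C)c(C=O)c1O | intermediate
5 | benzyl 2-[(2E)-3-(dimethylamino)prop-2-enoyl]-4-formyl-3-hydroxy-5-methylbenzoate (enaminone) | CN(C)/C=C/C(=O)c1c(C(=O)OCc2ccccc2)cc(C)c(C=O)c1O | intermediate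
6 | benzyl 8-formyl-7-methyl-4-oxo-4H-chromene-5-carboxylate | O=Cc1c(C)cc(C(=O)OCc2ccccc2)c2c(=O)ccoc12 | intermediate
7 | benzyl 8-ethynyl-7-methyl-4-oxo-4H-chromene-5-carboxylate | C#Cc1c(C)cc(C(=O)OCc2ccccc2)c2c(=O)ccoc12 | intermediate
8 | 1-bromo-2-methoxy-4-methylbenzene | COc1cc(C)ccc1Br | starting material
9 | (2-methoxy-4-methylphenyl)lithium | [Li]c1ccc(C)cc1OC | intermediate
10 | lithium pentacarbonyl[(2-methoxy-4-methylphenyl)(oxido)methylidene]chromate | [Li+].[O-]C(c1ccc(C)cc1OC)=[Cr](=C=O)(=C=O)(=C=O)(=C=O)=C=O | intermediate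
11 | pentacarbonyl[methoxy(2-methoxy-4-methylphenyl)methylidene]chromium | COC(c1ccc(C)cc1OC)=[Cr](=C=O)(=C=O)(=C=O)(=C=O)=C=O | intermediate
12 | Cr(CO)3 complex of benzyl 8-[(3E)-4-methoxy-4-(2-methoxy-4-methylphenyl)-1-oxobuta-1,3-dien-2-yl]-7-methyl-4-oxo-4H-chromene-5-carboxylate (π‑bound metal fragment written as a separate part) | CO/C(=C/C(=C=O)c1c(C)cc(C(=O)OCc2ccccc2)c2c(=O)ccoc12)c1ccc(C)cc1OC.O=C=[Cr](=C=O)=C=O | intermediate
13 | Cr(CO)3 complex of benzyl 8-(1-hydroxy-4,5-dimethoxy-7-methylnaphthalen-2-yl)-7-methyl-4-oxo-4H-chromene-5-carboxylate (π‑bound metal fragment written as a separate part) | COc1cc(C)cc2c(O)c(-c3c(C)cc(C(=O)OCc4ccccc4)c4c(=O)ccoc34)cc(OC)c12.O=C=[Cr](=C=O)=C=O | intermediate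
14 | benzyl 8-(5-methoxy-7-methyl-1,4-dioxo-1,4-dihydronaphthalen-2-yl)-7-methyl-4-oxo-4H-chromene-5-carboxylate | COc1cc(C)cc2c1C(=O)C=C(c1c(C)cc(C(=O)OCc3ccccc3)c3c(=O)ccoc13)C2=O | intermediate
15 | 8-(5-hydroxy-7-methyl-1,4-dioxo-1,4-dihydronaphthalen-2-yl)-7-methyl-4-oxo-4H-chromene-5-carboxylic acid | Cc1cc(O)c2c(c1)C(=O)C(c1c(C)cc(C(=O)O)c3c(=O)ccoc13)=CC2=O | target

**Step count and risks**

Total steps: 8. Longest linear sequence: 7 steps (steps 1, 2, 3, 4, 5, 7, 8).

Steps most likely to fail:

1. Step 7. Alkyne insertion may be slowed by the doubly ortho‑substituted aryl alkyne, or the intermediate may be diverted to indene, furan or cyclobutenone products instead of the phenol. The fallback generates the same kind of dienylketene without chromium, by a Moore‑type ring expansion, and sets out from alkyne 7 and bromide 8. [2+2] Cycloaddition of 7 with dichloroketene (Cl3CCOCl, Zn/Cu couple, Et2O) should give the 4,4‑dichlorocyclobutenone F1. Brief treatment with cold concentrated H2SO4 should hydrolyse the gem‑dichloride to the arylcyclobutenedione F2. Aryllithium 9, generated from 8 as in step 6 (THF, −78 °C, with CeCl3 if conjugate addition to the chromone interferes), should add to the less hindered carbonyl next to the ring CH to give the 4‑aryl‑4‑hydroxycyclobutenone F3. Heating (toluene or xylene, 110–140 °C) opens the four‑membered ring to the dienylketene, which closes the same C1–C8a bond and tautomerises to the hydroquinone F4. Oxidation (Ag2O, CH2Cl2) comes back to the route at quinone 14.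

2. Step 2. Sulfonylation may take place at the wrong hydroxyl or at both. The fallback differentiates the two hydroxyls while the ring is still symmetric and sets out from acetophenone 1. Mono‑triflation (Tf2O 1.0 equiv, pyridine, CH2Cl2, −78 °C) should give the mono‑triflate F5 without any regiochemical choice. Carbonylation under the conditions of step 3 should give the benzyl ester F6. Magnesium‑mediated ortho‑formylation (MgCl2, Et3N, paraformaldehyde, MeCN, reflux), which is specific for the position ortho to the phenol, comes back to the route at compound 4.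

3. Step 5. Methoxide or the phosphonate anion may add to C2 of the pyranone ring or transesterify the benzyl ester before the homologation is complete. The fallback avoids carbanion bases and sets out from aldehyde 6. Dibromo‑olefination (CBr4, PPh3, CH2Cl2, 0 °C) should give the 1,1‑dibromoalkene F7. Pd(PPh3)4‑catalysed hydrogenolysis with Bu3SnH should remove the bromine trans to the aryl group and give the (Z)‑bromoalkene F8. Anti‑elimination of HBr with Bu4NF (DMF, rt) comes back to the route at alkyne 7.

**Further compounds**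

F1 | step 7 | benzyl 8-(4,4-dichloro-3-oxocyclobut-1-en-1-yl)-7-methyl-4-oxo-4H-chromene-5-carboxylate | O=C1C=C(c2c(C)cc(C(=O)OCc3ccccc3)c3c(=O)ccoc23)C1(Cl)Cl
F2 | step 7 | benzyl 8-(3,4-dioxocyclobut-1-en-1-yl)-7-methyl-4-oxo-4H-chromene-5-carboxylate | O=C1C=C(c2c(C)cc(C(=O)OCc3ccccc3)c3c(=O)ccoc23)C1=O
F3 | step 7 | benzyl 8-[3-hydroxy-3-(2-methoxy-4-methylphenyl)-4-oxocyclobut-1-en-1-yl]-7-methyl-4-oxo-4H-chromene-5-carboxylate (racemic) | COc1cc(C)ccc1C1(O)C=C(c2c(C)cc(C(=O)OCc3ccccc3)c3c(=O)ccoc23)C1=O
F4 | step 7 | benzyl 8-(1,4-dihydroxy-5-methoxy-7-methylnaphthalen-2-yl)-7-methyl-4-oxo-4H-chromene-5-carboxylate | COc1cc(C)cc2c(O)c(-c3c(C)cc(C(=O)OCc4ccccc4)c4c(=O)ccoc34)cc(O)c12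
F5 | step 2 | 2-acetyl-3-hydroxy-5-methylphenyl trifluoromethanesulfonate | CC(=O)c1c(O)cc(C)cc1OS(=O)(=O)C(F)(F)F
F6 | step 2 | benzyl 2-acetyl-3-hydroxy-5-methylbenzoate | CC(=O)c1c(O)cc(C)cc1C(=O)OCc1ccccc1
F7 | step 5 | benzyl 8-(2,2-dibromoethenyl)-7-methyl-4-oxo-4H-chromene-5-carboxylate | BrC(Br)=Cc1c(C)cc(C(=O)OCc2ccccc2)c2c(=O)ccoc12
F8 | step 5 | benzyl 8-[(Z)-2-bromoethenyl]-7-methyl-4-oxo-4H-chromene-5-carboxylate | Br/C=C\c1c(C)cc(C(=O)OCc2ccccc2)c2c(=O)ccoc12
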